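## Structural features

Each half is numbered like a drimane (ring A: C1–C5 and C10; ring B: C5–C10; C11–C12 is the ethano bridge; primed locants for the saturated half, with C12 bound to C9'), and β means the face of a half that carries the C10 methyl group. The SMILES decodes to two homochiral 4,4,10-trimethyldecalin-3-ols (3R,5S,9S,10R and 3'R,5'S,8'R,9'S,10'R) that are cis-fused: H5, the C10 methyl group and the C9 side chain all lie on the β face of ring B, and the C3 hydroxyl is α, trans to H5, which is the 3α,5β pattern of the bile acids and not the trans fusion of the usual onoceranes. The halves differ only at C7–C8: ring B holds a trisubstituted alkene C7=C8, whereas ring B' is saturated with 8'β-H, so that the C8' methyl group is α and trans to the bridge. The stereocentres stand in two contiguous blocks, C5–C10–C9 and C5'–C10'–C9'–C8', each built around a quaternary carbon, while C3 and C3' are isolated behind the quaternary C4 and C4'. Fragile points are the C7=C8 alkene, which acid can move to C8=C9 or draw into cationic closure, and the strained cis-decalins themselves, in which a ring carbon must be axial on the neighbouring ring in either chair–chair form, so that purely thermodynamic arguments for C3 and C8' are unsafe. The real difficulty is threefold: the all-cis C5/C10/C9 triads, which neither the trans-fused terpene pool nor chair–chair polyene folding delivers; the bridge between the two hindered carbons C9 and C9'; and the distinction of two almost identical halves. The feature that the key step exploits is ring B itself: C5–C6–C7=C8–C9–C10 is a cyclohexene whose three sp3 stereocentres are all-cis, the exact retron of an endo Diels–Alder addition of an E-diene C6=C7–C8=C9 to a ring A alkene C5=C10, and because C9 and C9' share one C2H4 tether both B rings can come from a single bis-diene. In one sentence, the route is a two-directional, catalyst-controlled double Diels–Alder reaction of an achiral acyclic C12 bis-diene with two molecules of an achiral C9 formylcyclohexenone.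

## Logic of the disconnections

**16 back to 14.** No skeletal bond is cut. The C–H bonds of the two angular methyl groups on C10 and C10' are exchanged for C=O.
- Reason: the cycloaddition needs an acceptor on C10, and a formyl group is the acceptor that sits on the right carbon, has the endo preference in the required sense, and is erased to CH3 in one operation.
- Gain: none in size, but it opens the key cut.
- Demand: deoxygenation of two neopentyl aldehydes under conditions that spare an alkene and two free alcohols, which means base and no acid.

**14 back to 13 and 12.** The C7'–H and C8'–H bonds are cut (and the angular carbons are taken to the alcohol level).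
- Reason: this removes the only difference between the halves and the stereocentre C8'.
- Gain: 12 is C2-symmetric, with eight stereocentres in four identical pairs.
- Demand: hydrogen must be added to one alkene only and from the β face. The two ends of 12 are homotopic, so either gives 13, and the β-oriented angular CH2OH, which stands 1,3 to C8', serves as an internal director.

**12 back to 11.** The C3–H and C3'–H bonds are cut (together with the carbinol C–H bonds of the angular carbons).
- Reason: with C3 as a ketone, the ring A building block loses its only stereocentre and becomes achiral.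
- Gain: two stereocentres fewer, and no matched or mismatched pairing in the cycloaddition.
- Demand: the hydride must be delivered to the β face of two remote ketones. This is entrusted to a chiral reagent, because the conformational bias of the cis-decalin cannot be predicted safely.

**11 back to 5 and two molecules of 9 (key).** The bonds C5–C6, C9–C10, C5'–C6' and C9'–C10' are cut.
- Reason: both B rings are endo Diels–Alder retrons on one tether.
- Gain: four C–C bonds, two rings and six stereocentres (two of them quaternary) vanish, and a C30 tetracycle falls to an achiral acyclic C12 piece and an achiral monocyclic C9 piece. The hindered C9–C11–C12–C9' bridge never has to be formed, because it is already in 5.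
- Demand: "ortho" regiochemistry, endo topology, one enantioface of 9 twice over, and enough reactivity at a neopentyl β-carbon.

**5 back to 4, 2, 3 and 1.** The terminal C6=C7 and C6'=C7' double bonds are cut, then C8=C9 and C8'=C9'.
- Reason: each is a carbonyl olefination on a symmetric dialdehyde.
- Gain: C12 falls to C4 plus two C3 units.
- Demand: E geometry at C8=C9, which places C11 in the outside position of the diene and thereby fixes C9 in the key step.

**9 back to 8 and 6.** The C10–CHO bond and the C5–H bond (as C5–Br) are cut.
- Reason: the C5 carbonyl of 6 can enolise only toward C10, so a haloformylation places the formyl carbon without ambiguity.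
- Gain: a commercial symmetric diketone.
- Demand: reaction at one carbonyl only, and hydrogenolysis of C–Br without reduction of the enal.

## Other disconnections considered

**Alternative 1:** (the first that comes to mind) Cut the central C11–C12 bond and join two finished bicyclic C15 halves. The forward key step is alkylation of the lithiated left-half sulfone A1 with the right-half iodide A2, followed by reductive desulfonylation and desilylation.
- The union creates no stereocentre and no ring, so the real problem, two all-cis C5/C10/C9 triads, would have to be solved twice in separate sequences.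
- The obvious pool compounds (sclareolide-type drimanes) are trans-fused and of no use here.
- The displacement at C12 is β-branched and sits next to the quaternary C10', so it should be slow against elimination.
- Protecting groups and a sulfone are carried only to be removed.
- The chosen plan has the bridge from the start and makes both halves in one operation.

**Alternative 2:** Cut C4–C5 and C9–C10 in both halves. The forward key step is a Lewis acid-triggered, two-directional epoxide-opening cation–olefin tetracyclisation of the acyclic bis-epoxide A3. The stereochemical bookkeeping goes against it.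
- Anti addition gives a cis fusion only from a Z C5=C10 alkene.
- The 9α-H then requires a Z C8=C9 alkene with the bridge axial in the nascent ring B.
- A chair fold of ring A places the C3 oxygen cis to H5, whereas the target has them trans. A boat-like ring A or a later inversion at C3 would therefore be needed.
- Z-alkenes are also the ones most prone to stepwise cation chemistry, which leaks to the trans series.
- The termination cannot tell the two halves apart, nor place the alkene at C7=C8 rather than C8=C9.

**Alternative 3:** Keep the stereocentres of a cheap cyclic compound and cut its skeleton. Rings A and B of deoxycholic acid already hold 3α-OH, 5β-H, 8β-H, 9α-H and 10β-CH3, that is the whole array of the right half, with C14 as the future C8' methyl group. The forward key step is a Baeyer–Villiger cleavage of C12–C13 in the 4,4-dimethyl-12-ketone A4, followed by excision of ring D and the side chain.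
- The fit of the stereocentres is perfect, but C14 becomes a methyl group only after C13–C14 and C14–C15 are cut as well. That makes three C–C cleavages and the loss of ten carbons per half.
- The left half needs a further dehydrogenation to C7=C8.
- The two halves must still be joined at C12.
- Step economy is far worse than that of the chosen plan.

Key step: step 6

Assumption: the SMILES is taken literally, so both decalins are made cis-fused (5β-H, 10β-CH3, 3α-OH).
Assumption: the sense of induction in step 6 is derived from the formyl C–H···O model of protonated oxazaborolidine catalysis, by which the (S)-catalyst opens the Re face and the (R)-catalyst the Si face at the formyl-bearing carbon of an s-trans α-substituted enal; both catalyst antipodes are commercial.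

## Steps

Step 1
Reactants: 1 2,5-dimethoxytetrahydrofuran (cis/trans mixture)
Product: 2 succinaldehyde (butanedial)
Conditions: H2O, 90 °C; MeOH distilled off; CH2Cl2 extraction
Reagents that add atoms: water, O
Why: Hydrolysis of the cyclic bis-acetal, driven by removal of methanol; no stereocentre is involved, and 2 is used fresh because it oligomerises on storage.

Step 2
Reactants: 2 succinaldehyde; 3 2-(triphenyl-λ5-phosphanylidene)propanal (2.2 equiv)
Product: 4 (2E,6E)-2,7-dimethylocta-2,6-dienedial
Conditions: CH2Cl2, rt → 40 °C
Reagents that add atoms: none
Why: Two-directional Wittig olefination with a formyl-stabilised ylide, whose reversible addition favours the E trisubstituted enal at both ends; the conjugated product aldehydes are less electrophilic than 2, so each end should react only once.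

Step 3
Reactants: 4 (2E,6E)-2,7-dimethylocta-2,6-dienedial
Product: 5 (3E,7E)-3,8-dimethyldeca-1,3,7,9-tetraene
Conditions: Ph3PCH3Br, KOtBu, THF, 0 °C → rt
Reagents that add atoms: methyltriphenylphosphonium bromide, C[P+](c1ccccc1)(c1ccccc1)c1ccccc1.[Br-]
Why: Wittig methylenation with the non-stabilised ylide adds 1,2 to both enals; the C8=C9 and C8'=C9' geometries from step 2 are untouched, so both dienes carry the tether in the outside (E) position.

Step 4
Reactants: 6 2,2-dimethylcyclohexane-1,3-dione
Product: 8 2-bromo-3,3-dimethyl-4-oxocyclohex-1-ene-1-carbaldehyde, via bromovinyl iminium bromide 7 (not isolated)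
Conditions: DMF (2.4 equiv), PBr3 (2.0 equiv), CHCl3, 0 → 60 °C; then ice-water
Reagents that add atoms: N,N-dimethylformamide, CN(C)C=O; phosphorus tribromide, BrP(Br)Br; water, O
Why: Vilsmeier–Haack–Arnold bromoformylation of a cyclic ketone: the enol can form only away from the quaternary carbon, is formylated at the future C10, and bromide replaces the activated oxygen at the future C5. The two carbonyls of 6 are equivalent, so only one mono-product exists, and limited reagent together with the positive charge of 7 should hold back a second attack.

Step 5
Reactants: 8 2-bromo-3,3-dimethyl-4-oxocyclohex-1-ene-1-carbaldehyde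
Product: 9 3,3-dimethyl-4-oxocyclohex-1-ene-1-carbaldehyde
Conditions: Pd(PPh3)4 (5 mol%), HCO2H, Et3N, DMF, 60 °C
Reagents that add atoms: none
Why: Palladium-catalysed formate hydrogenolysis of a vinyl halide: zerovalent palladium inserts into the activated C5–Br bond (a vinylogous acyl bromide), formate loses CO2 to give the palladium hydride, and reductive elimination leaves C5–H. The ketone and aldehyde are inert, and the neopentyl β-carbon disfavours conjugate reduction.

Step 6
Reactants: 5 (3E,7E)-3,8-dimethyldeca-1,3,7,9-tetraene; 9 3,3-dimethyl-4-oxocyclohex-1-ene-1-carbaldehyde (2.3 equiv)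
Product: 11 C2-symmetric bis-adduct (two cis-fused Δ7-octalin halves joined C9–C11–C12–C9'; each half with C3 ketone; C4 gem-dimethyl; C8 methyl; C10 formyl; H5/CHO/C9 chain all β), via mono-adduct 10 (not isolated)
Conditions: (R)-3,3-diphenyl-1-(2-methylphenyl)tetrahydro-1H,3H-pyrrolo[1,2-c][1,3,2]oxazaborole (25 mol%), HN(SO2CF3)2 (20 mol%), CH2Cl2, −40 → 0 °C
Reagents that add atoms: none
Why: Two successive Lewis acid-catalysed [4+2] cycloadditions, the closest known type being the enantioselective Diels–Alder reaction of α-substituted enals under protonated oxazaborolidine catalysis: boron binds the formyl oxygen of 9, lowers its LUMO and lets the C6–C5 bond (unsubstituted diene terminus to the β-carbon) run ahead of the C9–C10 bond. Each ring B closes as a six-membered carbocycle in a concerted suprafacial–suprafacial [π4s+π2s] mode through a boat-like transition state, first in 10 and then at the remote second diene. C5 and C10 are controlled by the dienophile geometry: C1 and C4 are cis on the ring A alkene, so suprafacial addition leaves H5 and the formyl group cis, which is the cis ring fusion. C9 is controlled by the E geometry of C8=C9 (C11 outside) together with the endo position of the formyl group, which is favoured by secondary overlap and because only this arrangement turns ring A and the C4 methyl groups away from the diene; C11 therefore ends cis to CHO and H5. The absolute sense comes from the catalyst: the formyl C–H···O contact holds the s-trans enal over one phenyl group, the (R)-catalyst leaves the Si face at C10 and C5 open, and since both events obey the same control the homochiral 11 should dominate while heterochiral pairing is removed as a diastereomer, which raises the enantiopurity of 11. Regioselectivity (C9 to C10) is needed against the opposing bias of the C8 methyl group and is secured by the terminal alkyl substituent at C9, as in 1-vinylcyclohexene-type dienes, and by the fact that only the CH2 terminus C6 can reach the neopentyl carbon C5. Chemoselectivity is secured because the C3 ketone is unconjugated and shielded by C4, so that it neither activates a second alkene nor holds the catalyst.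

Step 7
Reactants: 11 C2-symmetric bis-adduct
Product: 12 C2-symmetric tetraol (3α-OH and 3'α-OH; angular CH2OH on C10 and C10'; both Δ7 alkenes intact)
Conditions: (S)-1-methyl-3,3-diphenyltetrahydro-1H,3H-pyrrolo[1,2-c][1,3,2]oxazaborole (40 mol%), BH3·SMe2, THF, −20 °C; MeOH, then aq NH4Cl
Reagents that add atoms: none
Why: Corey–Bakshi–Shibata reduction: each C3 ketone is a 2,2-dimethylcyclohexanone with C4 as the large and C2 as the small group, so the (S)-catalyst should deliver hydride to the β face and give the 3R (3α) alcohol at both remote, independent sites. The aldehydes are reduced along the way to the angular CH2OH groups needed in step 8, and carbonyl reduction is much faster than hydroboration of hindered trisubstituted alkenes at this temperature.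

Step 8
Reactants: 12 C2-symmetric tetraol
Product: 13 7',8'-dihydro tetraol (8'β-H; 8'α-CH3; C7=C8 retained in the other half)
Conditions: [Ir(cod)(PCy3)(py)]PF6 (5 mol%), H2 (1 atm), CH2Cl2, 0 °C → rt, stopped at partial conversion; 12 recovered
Reagents that add atoms: none
Why: Hydroxyl-directed homogeneous hydrogenation: the cationic monovalent iridium centre binds the β-oriented angular CH2OH (1,3 to C8') and the C7'=C8' alkene together, so both hydrogens arrive from the β face and set 8'β-H with the methyl group α. The two ends of 12 are homotopic, so reduction of either alkene gives the same 13, and over-reduction is limited by stopping early and recycling 12.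

Step 9
Reactants: 13 7',8'-dihydro tetraol
Product: 14 dialdehyde diol (C10 and C10' formyl; 3α-OH and 3'α-OH free)
Conditions: 2,2,6,6-tetramethylpiperidin-1-oxyl (TEMPO, 20 mol%), PhI(OAc)2 (2.4 equiv), CH2Cl2, rt
Reagents that add atoms: none
Why: Oxoammonium oxidation is strongly biased toward primary alcohols, and the secondary C3 carbinols are further shielded by the C4 gem-dimethyl group. The 3α-oxygen and the β-formyl group lie on opposite faces of ring A, so no lactol can form, and the alkene is inert.

Step 10
Reactants: 14 dialdehyde diol
Product: 16 target diol CNP0194061.2, via bis-hydrazone 15 (not isolated)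
Conditions: N2H4·H2O, diethylene glycol, 130 °C; then KOH, 200 °C, N2 atmosphere
Reagents that add atoms: none
Why: Wolff–Kishner reduction in the Huang-Minlon form turns both angular formyl groups into methyl groups through hydrazone tautomerisation and loss of N2. The aldehydes have no α-hydrogen, so nothing can epimerise or condense, and the unactivated alkene and the alkoxides are inert to base.

## Compound list

1 | 2,5-dimethoxytetrahydrofuran (cis/trans mixture) | COC1CCC(OC)O1 | starting material
2 | succinaldehyde | O=CCCC=O | intermediate
3 | 2-(triphenyl-λ5-phosphanylidene)propanal | CC(C=O)=P(c1ccccc1)(c1ccccc1)c1ccccc1 | starting material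
4 | (2E,6E)-2,7-dimethylocta-2,6-dienedial | O=C/C(C)=C/CC/C=C(\C)C=O | intermediate
5 | (3E,7E)-3,8-dimethyldeca-1,3,7,9-tetraene | C=C/C(C)=C/CC/C=C(\C)C=C | intermediate
6 | 2,2-dimethylcyclohexane-1,3-dione | CC1(C)C(=O)CCCC1=O | starting material
7 | [(2-bromo-3,3-dimethyl-4-oxocyclohex-1-en-1-yl)methylidene]dimethylammonium bromide | C[N+](C)=CC1=C(Br)C(C)(C)C(=O)CC1.[Br-] | intermediate (not isolated)
8 | 2-bromo-3,3-dimethyl-4-oxocyclohex-1-ene-1-carbaldehyde | CC1(C)C(=O)CCC(C=O)=C1Br | intermediate
9 | 3,3-dimethyl-4-oxocyclohex-1-ene-1-carbaldehyde | CC1(C)C=C(C=O)CCC1=O | intermediate
10 | mono-adduct: cis-fused 10-formyl-4,4,8-trimethyl-3-oxo-Δ7-octalin with a (3E)-4-methylhexa-3,5-dien-1-yl chain on C9; H5, CHO and chain all β | CC1=CC[C@@H]2C(C)(C)C(=O)CC[C@]2(C=O)[C@H]1CC/C=C(\C)C=C | intermediate (not isolated)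
11 | C2-symmetric bis-adduct: 1,2-bis(10-formyl-4,4,8-trimethyl-3-oxo-Δ7-octalin-9-yl)ethane, cis-fused, H5, CHO and C9 chain all β in both halves | CC1=CC[C@@H]2C(C)(C)C(=O)CC[C@]2(C=O)[C@H]1CC[C@H]1C(C)=CC[C@@H]2C(C)(C)C(=O)CC[C@@]21C=O | intermediate
12 | C2-symmetric tetraol: as 11 with 3α-OH (3R) and angular CH2OH in both halves | CC1=CC[C@@H]2C(C)(C)[C@H](O)CC[C@]2(CO)[C@H]1CC[C@H]1C(C)=CC[C@@H]2C(C)(C)[C@H](O)CC[C@@]21CO | intermediate
13 | 7',8'-dihydro tetraol: as 12 with ring B' saturated, 8'β-H, 8'α-CH3 (8'R) | CC1=CC[C@@H]2C(C)(C)[C@H](O)CC[C@]2(CO)[C@H]1CC[C@H]1[C@H](C)CC[C@@H]2C(C)(C)[C@H](O)CC[C@@]21CO | intermediate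
14 | dialdehyde diol: as 13 with formyl groups on C10 and C10' | CC1=CC[C@@H]2C(C)(C)[C@H](O)CC[C@]2(C=O)[C@H]1CC[C@H]1[C@H](C)CC[C@@H]2C(C)(C)[C@H](O)CC[C@@]21C=O | intermediate
15 | bis-hydrazone of 14 | CC1=CC[C@@H]2C(C)(C)[C@H](O)CC[C@]2(/C=N/N)[C@H]1CC[C@H]1[C@H](C)CC[C@@H]2C(C)(C)[C@H](O)CC[C@@]21/C=N/N | intermediate (not isolated)
16 | target: 1-[(1S,4aS,6R,8aR)-6-hydroxy-2,5,5,8a-tetramethyl-1,4,4a,5,6,7,8,8a-octahydronaphthalen-1-yl]-2-[(1S,2R,4aS,6R,8aR)-6-hydroxy-2,5,5,8a-tetramethyldecahydronaphthalen-1-yl]ethane | CC1=CC[C@@H]2C(C)(C)[C@H](O)CC[C@]2(C)[C@H]1CC[C@H]1[C@H](C)CC[C@@H]2C(C)(C)[C@H](O)CC[C@@]21C | target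

## Step count and least certain steps

Total step count: 10. Longest linear sequence: 8 (steps 1–3 and 6–10); steps 4 and 5 form the second, two-step branch.

**Step 6 (key step).**
- Most likely failure: insufficient rate. C5 is neopentyl and C10 becomes quaternary, so acid-induced oligomerisation of 5 or cation–olefin closure of its 1,5-diene unit may overtake the cycloaddition.
- Further risks: erosion of regiocontrol by the opposing bias of the C8 methyl group, and stalling after the first addition.
- Fallback: give up catalyst control of absolute configuration in the cycloaddition and take it from the ketone reduction instead. It sets out from 5 and 9.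
  - A stoichiometric strong achiral Lewis acid (AlBr3/AlMe3 in toluene–CH2Cl2) or 12–15 kbar should give 11 beside the enantiomeric bis-adduct F1 and the heterochiral meso bis-adduct F2.
  - F2 is removed as a diastereomer by chromatography or crystallisation.
  - The racemate is submitted to the conditions of step 7. Because the reduction catalyst fixes C3 and C3' as R in both antipodes, 11 gives 12 and F1 gives the diastereomeric tetraol F3, which is separated.
  - The fallback returns to the route at 12. On statistical grounds it sacrifices about three quarters of the material.

**Step 8.**
- Most likely failure: loss of control over the extent of reduction. The two alkenes are remote and independent, so the mono-reduced compound can at best be about half of the mixture on statistical grounds.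
- Further risks: iridium hydride-mediated migration of the alkene to the tetrasubstituted position, and weak direction because four hydroxyl groups compete for the metal.
- Fallback: move the reduction to the end and change its mechanism. It sets out from 12.
  - TEMPO/PhI(OAc)2 gives the bis-ene dialdehyde diol F4.
  - Hydrazine gives the bis-ene bis-hydrazone F5.
  - KOH at 200 °C gives the C2-symmetric bis-ene diol F6.
  - A radical hydrogen-atom-transfer hydrogenation (Mn(dpm)3, PhSiH3, tBuOOH, iPrOH), run to partial conversion, forms the tertiary C8' radical and should quench it so that the methyl group ends trans to the bridge.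
  - The fallback returns to the route at 16.

**Step 4.**
- Most likely failure: over-reaction at the second carbonyl, since the first functionalisation deactivates it only weakly. Acid-promoted fragmentation of the non-enolisable 1,3-diketone is a further risk.
- Fallback: a classical 1,3-carbonyl transposition on a protected ketone. It sets out from 6.
  - Ethylene glycol/TsOH gives the keto ketal F7.
  - Claisen formylation (HCO2Et, NaH) gives the hydroxymethylidene ketone F8.
  - 2-Iodopropane/K2CO3 gives the isopropyl enol ether F9.
  - LiAlH4 gives the allylic alcohol F10.
  - Aqueous HCl unmasks the enal by allylic transposition and cleaves the ketal.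
  - The fallback returns to the route at 9, bypassing 8 and step 5.

**Step 7.**
- Most likely failure: a mismatch between the catalyst and the intrinsic facial bias of the strained cis-decalin, which cannot be predicted safely because both chair–chair forms are congested. Slow reduction next to C4 could also let hydroboration of the alkenes compete.
- Fallback: give up catalyst control for substrate control on a different substrate. It sets out from 11.
  - LiAlH(OtBu)3 at −78 °C reduces only the aldehydes and gives the diketo diol F11.
  - The bulky hydride LiBH(sBu)3 then reduces the ketones.
  - In the form with the angular carbon axial on ring A, the axial trajectory on the α face is closed by the axial C6. The bulky hydride should therefore enter along the equatorial trajectory from the β face and give the 3α alcohols.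
  - The fallback returns to the route at 12.

## Further compounds

F1 | step 6 | enantiomeric bis-adduct (ent-11) | CC1=CC[C@H]2C(C)(C)C(=O)CC[C@@]2(C=O)[C@@H]1CC[C@@H]1C(C)=CC[C@H]2C(C)(C)C(=O)CC[C@]21C=O
F2 | step 6 | heterochiral meso bis-adduct | CC1=CC[C@@H]2C(C)(C)C(=O)CC[C@]2(C=O)[C@H]1CC[C@@H]1C(C)=CC[C@H]2C(C)(C)C(=O)CC[C@]21C=O
F3 | step 6 | diastereomeric tetraol (3R,3'R alcohols on the mirror-image skeleton) | CC1=CC[C@H]2C(C)(C)[C@H](O)CC[C@@]2(CO)[C@@H]1CC[C@@H]1C(C)=CC[C@H]2C(C)(C)[C@H](O)CC[C@]21CO
F4 | step 8 | bis-ene dialdehyde diol | CC1=CC[C@@H]2C(C)(C)[C@H](O)CC[C@]2(C=O)[C@H]1CC[C@H]1C(C)=CC[C@@H]2C(C)(C)[C@H](O)CC[C@@]21C=O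
F5 | step 8 | bis-ene bis-hydrazone | CC1=CC[C@@H]2C(C)(C)[C@H](O)CC[C@]2(/C=N/N)[C@H]1CC[C@H]1C(C)=CC[C@@H]2C(C)(C)[C@H](O)CC[C@@]21/C=N/N
F6 | step 8 | C2-symmetric bis-ene diol | CC1=CC[C@@H]2C(C)(C)[C@H](O)CC[C@]2(C)[C@H]1CC[C@H]1C(C)=CC[C@@H]2C(C)(C)[C@H](O)CC[C@@]21C
F7 | step 4 | keto ketal, 6,6-dimethyl-1,4-dioxaspiro[4.5]decan-7-one | O=C1CCCC2(OCCO2)C1(C)C
F8 | step 4 | hydroxymethylidene ketone, 8-(hydroxymethylidene)-6,6-dimethyl-1,4-dioxaspiro[4.5]decan-7-one | O=C1C(=CO)CCC2(OCCO2)C1(C)C
F9 | step 4 | isopropyl enol ether, (E)-8-(isopropoxymethylidene)-6,6-dimethyl-1,4-dioxaspiro[4.5]decan-7-one | O=C1/C(=C/OC(C)C)CCC2(OCCO2)C1(C)C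
F10 | step 4 | allylic alcohol, (E)-8-(isopropoxymethylidene)-6,6-dimethyl-1,4-dioxaspiro[4.5]decan-7-ol (racemic) | OC1/C(=C/OC(C)C)CCC2(OCCO2)C1(C)C
F11 | step 7 | diketo diol (C3 and C3' ketones, angular CH2OH groups) | CC1=CC[C@@H]2C(C)(C)C(=O)CC[C@]2(CO)[C@H]1CC[C@H]1C(C)=CC[C@@H]2C(C)(C)C(=O)CC[C@@]21CO
A1 | alternative 1 | left-half sulfone (cis-fused 3α-silyloxy-drim-7-en-11-yl phenyl sulfone) | CC1=CC[C@@H]2C(C)(C)[C@H](O[Si](C)(C)C(C)(C)C)CC[C@]2(C)[C@H]1CS(=O)(=O)c1ccccc1
A2 | alternative 1 | right-half iodide (cis-fused 3α-silyloxy-8α-methyl-drimane 11-iodide) | IC[C@H]1[C@H](C)CC[C@@H]2C(C)(C)[C@H](O[Si](C)(C)C(C)(C)C)CC[C@@]21C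
A3 | alternative 2 | (3R,6Z,10Z,14Z,18Z,22R)-2,3:22,23-diepoxy-2,3,22,23-tetrahydrosqualene | CC1(C)O[C@@H]1CC/C(C)=C\CC/C(C)=C\CC/C=C(/C)CC/C=C(/C)CC[C@H]1OC1(C)C
A4 | alternative 3 | 3α-hydroxy-4,4-dimethyl-12-oxo-5β-cholan-24-oic acid | C[C@H](CCC(=O)O)[C@H]1CC[C@@H]2[C@@]1(C(=O)C[C@H]3[C@H]2CC[C@H]4[C@@]3(CC[C@H](C4(C)C)O)C)C
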